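**Plan**

1. Numbering of the bicycle: N1, O2, C3, C3a, C4, C5, C6, C6a. The retrosynthesis cuts, in this order: both pyridine–chain bonds (twofold B-alkyl Suzuki–Miyaura coupling of a bis-terminal alkene with two equivalents of 3-bromopyridine), C3–H (hydride reduction of a cyclic hemiketal), O2–C3 (hemiketal closure), N1–O2 (N-oxygenation of a secondary amine), and last C5–C6 together with C3a–C6a in one formal [3+2] event.
2. Feature that allows this event: the carbocycle C3a–C4–C5–C6–C6a is bare at C4, C5 and C6, and C3a carries the oxygen-bearing C3 next to the nitrogen-bearing C6a. With C3 at the ketone level this is a 2-aminocyclopentyl ketone, the product of opening a cyclopropyl ketone (C3a, C4, C5) by ketyl radical relay and closing it over an N-vinyl carbamate (C6, C6a).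
3. Forward order: cyclopentane ring first (step 3), isoxazolidine ring next (N–O in step 5, O–C3 in step 6, C3–H in step 7), the two pyridine rings joined to the two chain ends last (step 8).
4. Stereochemistry: C6a is set in the key step under control of a chiral bis(phosphine oxide) on samarium. C3a is relayed from C6a by the cis ring fusion when the hemiketal closes (epimerisable α-carbon). C3 is relayed by hydride attack on the convex face of the bicyclic oxocarbenium ion.

Key step: step 3

Remark: BINAPO is 2,2'-bis(diphenylphosphoryl)-1,1'-binaphthyl; the antipode that gives the (1R) configuration in step 3 is the one to use (both antipodes are commercial).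
Remark: hemiketal 12 is handled as a mixture of epimers at its hemiketal carbon, which becomes planar again in step 7.
Remark: step 8 consumes two molecules of 3-bromopyridine (14) and one molecule of 9-BBN-H dimer per molecule of 13; the second molecule of 14 is entered under "Reagents that add atoms".

**Step 1**
Reactants: 1 N-methoxy-N-methylcyclopropanecarboxamide; 2 8-bromooct-1-ene
Product: 4 1-cyclopropylnon-8-en-1-one, via oct-7-en-1-ylmagnesium bromide 3 (not isolated)
Conditions: Mg, I2 (cat.), THF, rt to 40 °C; then 1, THF, 0 °C; aq. HCl (1 M)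
Reagents that add atoms: magnesium, [Mg] (held only in intermediate 3; no reagent atom remains in 4)
Why: Weinreb ketone synthesis, in which the Grignard reagent adds once because the chelated tetrahedral adduct persists until the acidic work-up; no stereocentre is formed.

**Step 2**
Reactants: 5 tert-butyl N-ethenylcarbamate; 6 12-bromododec-1-ene
Product: 7 tert-butyl N-(dodec-11-en-1-yl)-N-ethenylcarbamate
Conditions: NaH, DMF, 0 °C; then 6, rt
Reagents that add atoms: none
Why: N-alkylation of a carbamate anion (SN2 at a primary bromide) after deprotonation of the N–H by sodium hydride; no stereocentre is formed.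

**Step 3**
Reactants: 4 1-cyclopropylnon-8-en-1-one; 7 tert-butyl N-(dodec-11-en-1-yl)-N-ethenylcarbamate
Product: 8 tert-butyl (dodec-11-en-1-yl)[(1R,2S)-2-(non-8-enoyl)cyclopentyl]carbamate
Conditions: SmI2 (15 mol %), Sm powder (15 mol %), BINAPO (20 mol %, antipode that gives 1R), 7 (3 equiv), THF, 45 °C
Reagents that add atoms: none
Why: Proposed new method: divalent samarium gives the ketyl of 4, the cyclopropane opens to a trivalent samarium enolate (its carbon is the later C3a) carrying a primary radical (later C5), this radical adds to the CH2 end of the N-vinyl group of 7 (bond C5–C6), and the α-carbamoyl radical closes onto the enolate carbon (bond C3a–C6a) to a new ketyl that returns its electron to trivalent samarium. The closest known reaction type is the SmI2/samarium-metal-catalysed radical-relay formal [3+2] cycloaddition of alkyl cyclopropyl ketones with alkenes, joined to the ligand control known for BINAPO in stoichiometric SmI2 ketyl–olefin coupling; new are the electron-rich N-vinyl carbamate as partner and a chiral ligand kept on samarium through catalytic turnover. The cyclopentane closes by 5-exo-trig radical cyclisation onto the enolate C=C. Both new stereocentres arise in this closure: samarium holding the C2-symmetric ligand is bound to the enolate oxygen and is expected to take up the carbamate carbonyl as well, which should put nitrogen and acyl group cis and let the ligand choose the face of the α-carbamoyl radical, hence (1R) at the nitrogen-bearing carbon, while the (2S) acyl-bearing carbon is epimerisable and is fixed for good in step 6. The step needs attack at the vinyl terminus (secured by the carbamoyl-stabilised adduct radical), preference for 7 over the two isolated terminal alkenes (secured by its excess and its conjugated N-vinyl group) and facial control at the nitrogen-bearing carbon (ligand), and any trans isomer is to be removed by chromatography so that only material of one configuration at that carbon is carried on. Ring opening and back electron transfer are reversible, so an opened radical that fails to add should return to 4.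

**Step 4**
Reactants: 8 tert-butyl (dodec-11-en-1-yl)[(1R,2S)-2-(non-8-enoyl)cyclopentyl]carbamate
Product: 9 1-[(1S,2R)-2-(dodec-11-en-1-ylamino)cyclopentyl]non-8-en-1-one hydrochloride
Conditions: HCl (4 M in 1,4-dioxane), CH2Cl2, 0 °C to rt
Reagents that add atoms: hydrogen chloride, Cl
Why: Acidolysis of the tert-butyl carbamate (Boc cleavage) gives the amine, kept as its hydrochloride to guard the β-amino ketone against elimination; the ring stereocentres are not touched.

**Step 5**
Reactants: 9 1-[(1S,2R)-2-(dodec-11-en-1-ylamino)cyclopentyl]non-8-en-1-one hydrochloride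
Product: 10 1-[(1S,2R)-2-[(benzoyloxy)(dodec-11-en-1-yl)amino]cyclopentyl]non-8-en-1-one
Conditions: (PhCO2)2, K2HPO4, DMF, rt
Reagents that add atoms: dibenzoyl peroxide, O=C(OOC(=O)c1ccccc1)c1ccccc1
Why: Electrophilic N-oxygenation of a secondary amine by a diacyl peroxide (SN2 at peroxide oxygen) installs the N–O bond as the O-benzoyl hydroxylamine without touching the terminal alkenes, and the buffered medium should leave both stereocentres as they are.

**Step 6**
Reactants: 10 1-[(1S,2R)-2-[(benzoyloxy)(dodec-11-en-1-yl)amino]cyclopentyl]non-8-en-1-one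
Product: 12 (3aS,6aR)-1-(dodec-11-en-1-yl)-3-(oct-7-en-1-yl)hexahydro-1H-cyclopenta[c][1,2]oxazol-3-ol, via N-hydroxy amino ketone 11 (not isolated)
Conditions: K2CO3 (0.3 equiv), MeOH, 0 °C
Reagents that add atoms: none
Why: Transesterification frees the hydroxylamine oxygen, which adds to the ketone in a 5-exo-trig hemiketalisation (ring–chain tautomerism of a β-hydroxyamino ketone); only the cis-fused bicycle can close, so the acyl-bearing carbon, epimerisable through the enol under the mild base, should settle as (3aS) relative to the fixed (6aR) centre.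

**Step 7**
Reactants: 12 (3aS,6aR)-1-(dodec-11-en-1-yl)-3-(oct-7-en-1-yl)hexahydro-1H-cyclopenta[c][1,2]oxazol-3-ol
Product: 13 (3S,3aS,6aR)-1-(dodec-11-en-1-yl)-3-(oct-7-en-1-yl)hexahydro-1H-cyclopenta[c][1,2]oxazole
Conditions: Et3SiH, BF3·OEt2, CH2Cl2, −78 to −20 °C
Reagents that add atoms: none
Why: Ionic hydrogenation of a cyclic hemiketal, in which BF3 ionises the hemiketal to an oxocarbenium ion and triethylsilane should deliver hydride to the convex face of the cis-fused bicycle, anti to the adjacent C3a–C4 bond, which places the new hydrogen cis to both ring-fusion hydrogens and sets (3S).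

**Step 8**
Reactants: 13 (3S,3aS,6aR)-1-(dodec-11-en-1-yl)-3-(oct-7-en-1-yl)hexahydro-1H-cyclopenta[c][1,2]oxazole; 14 3-bromopyridine
Product: 16 (3S,3aS,6aR)-1-[12-(pyridin-3-yl)dodecyl]-3-[8-(pyridin-3-yl)octyl]hexahydro-1H-cyclopenta[c][1,2]oxazole, via twofold B-alkyl-9-BBN adduct 15 (not isolated)
Conditions: 9-BBN-H dimer (1.1 equiv), THF, 0 °C to rt; then 14 (2.5 equiv), PdCl2(dppf) (10 mol %), aq. NaOH (3 M), THF, 65 °C
Reagents that add atoms: 3-bromopyridine, Brc1cccnc1 (the second equivalent of 14); 9-borabicyclo[3.3.1]nonane dimer, B1C2CCCC1CCC2.B1C2CCCC1CCC2 (written as its two monomer units and held only in intermediate 15)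
Why: Twofold anti-Markovnikov hydroboration, in which each terminal alkene takes up one B–H unit of the dimer, followed by twofold B-alkyl Suzuki–Miyaura coupling, in which each B-alkyl group is joined to one molecule of 3-bromopyridine, installs both pyridine rings in one operation; no stereocentre is touched and the N–O bond should be inert to the borane, to zerovalent palladium and to aqueous base.

**Compound list**

1 | N-methoxy-N-methylcyclopropanecarboxamide | CON(C)C(=O)C1CC1 | starting material
2 | 8-bromooct-1-ene | C=CCCCCCCBr | starting material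
3 | oct-7-en-1-ylmagnesium bromide | C=CCCCCCC[Mg]Br | intermediate
4 | 1-cyclopropylnon-8-en-1-one | C=CCCCCCCC(=O)C1CC1 | intermediate
5 | tert-butyl N-ethenylcarbamate | C=CNC(=O)OC(C)(C)C | starting material
6 | 12-bromododec-1-ene | C=CCCCCCCCCCCBr | starting material
7 | tert-butyl N-(dodec-11-en-1-yl)-N-ethenylcarbamate | C=CCCCCCCCCCCN(C=C)C(=O)OC(C)(C)C | intermediate
8 | tert-butyl (dodec-11-en-1-yl)[(1R,2S)-2-(non-8-enoyl)cyclopentyl]carbamate (cis) | C=CCCCCCCC(=O)[C@H]1CCC[C@H]1N(CCCCCCCCCCC=C)C(=O)OC(C)(C)C | intermediate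
9 | 1-[(1S,2R)-2-(dodec-11-en-1-ylamino)cyclopentyl]non-8-en-1-one hydrochloride | C=CCCCCCCC(=O)[C@H]1CCC[C@H]1NCCCCCCCCCCC=C.Cl | intermediate
10 | 1-[(1S,2R)-2-[(benzoyloxy)(dodec-11-en-1-yl)amino]cyclopentyl]non-8-en-1-one | C=CCCCCCCC(=O)[C@H]1CCC[C@H]1N(CCCCCCCCCCC=C)OC(=O)c1ccccc1 | intermediate
11 | 1-[(1S,2R)-2-[(dodec-11-en-1-yl)(hydroxy)amino]cyclopentyl]non-8-en-1-one | C=CCCCCCCC(=O)[C@H]1CCC[C@H]1N(O)CCCCCCCCCCC=C | intermediate
12 | (3aS,6aR)-1-(dodec-11-en-1-yl)-3-(oct-7-en-1-yl)hexahydro-1H-cyclopenta[c][1,2]oxazol-3-ol (cis-fused hemiketal, both epimers at C3) | C=CCCCCCCCCCCN2OC(O)(CCCCCCC=C)[C@H]3CCC[C@H]32 | intermediate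
13 | (3S,3aS,6aR)-1-(dodec-11-en-1-yl)-3-(oct-7-en-1-yl)hexahydro-1H-cyclopenta[c][1,2]oxazole | C=CCCCCCCCCCCN2O[C@@H](CCCCCCC=C)[C@H]3CCC[C@H]32 | intermediate
14 | 3-bromopyridine | Brc1cccnc1 | starting material
15 | (3S,3aS,6aR)-1-[12-(9-borabicyclo[3.3.1]nonan-9-yl)dodecyl]-3-[8-(9-borabicyclo[3.3.1]nonan-9-yl)octyl]hexahydro-1H-cyclopenta[c][1,2]oxazole | B1(CCCCCCCCCCCCN2O[C@@H](CCCCCCCCB4C5CCCC4CCC5)[C@H]3CCC[C@H]32)C6CCCC1CCC6 | intermediate
16 | (3S,3aS,6aR)-1-[12-(pyridin-3-yl)dodecyl]-3-[8-(pyridin-3-yl)octyl]hexahydro-1H-cyclopenta[c][1,2]oxazole (CNP0267546.1) | c1cncc(CCCCCCCCCCCCN2O[C@@H](CCCCCCCCc3cccnc3)[C@H]3CCC[C@H]32)c1 | target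

Total step count: 8. Longest linear sequence: 7 steps (steps 1, 3, 4, 5, 6, 7, 8).

**Steps most likely to fail**

Step 3 (proposed new method). The opened radical may be reduced by hydrogen abstraction, or may revert, faster than it adds to the electron-rich N-vinyl carbamate. The phosphine oxide may hold trivalent samarium so firmly that turnover stops, or the ligand may discriminate the faces of the α-carbamoyl radical poorly. The fallback uses known chemistry, sets out from Grignard reagent 3 and bromide 6, and comes back at 9. Commercial (1S,2R)-2-[(tert-butoxycarbonyl)amino]cyclopentane-1-carboxylic acid F1 is coupled with N,O-dimethylhydroxylamine hydrochloride (EDC·HCl, iPr2NEt, CH2Cl2) to tert-butyl N-[(1R,2S)-2-[methoxy(methyl)carbamoyl]cyclopentyl]carbamate F2. Addition of 3 (2.5 equiv, THF, −20 °C) should give tert-butyl N-[(1R,2S)-2-(non-8-enoyl)cyclopentyl]carbamate F3. HCl in 1,4-dioxane should give 1-[(1S,2R)-2-aminocyclopentyl]non-8-en-1-one hydrochloride F4. Kornblum oxidation of 6 (DMSO, NaHCO3, 120 °C) should give dodec-11-enal F5. Reductive amination of F4 with F5 (NaBH(OAc)3, Et3N, 1,2-dichloroethane), followed by HCl, should give 9, with the nitrogen-bearing stereocentre bought and not made.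

Step 6. Under carbonate in methanol the O-benzoyl hydroxylamine or the freed N-hydroxy amine may undergo base-induced β-elimination from the ketone enolate (retro-aza-Michael). This removes the nitrogen and, through re-addition, would erode the configuration at the nitrogen-bearing carbon. The fallback sets out from 9 and comes back at 12 without passing 10. The amine freed from 9 (NaHCO3) is N-hydroxylated directly by oxygen-atom transfer from 2-(phenylsulfonyl)-3-phenyloxaziridine (CH2Cl2, 0 °C), so no alkoxide base is present. N-hydroxy amine 11 should then close to 12 on its own, and any trans material is left to equilibrate under the acid of step 7. No new compound arises.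

Step 7. Hydride may be delivered to the wrong face of the oxocarbenium ion, or the Lewis acid may open the N–O–C unit before reduction. The fallback sets out from 8 (cis isomer) and comes back at 13. It sets C3 by reagent control and closes the ring by SN2 instead. Reduction of 8 with catecholborane and (S)-2-methyl-CBS-oxazaborolidine (toluene, −78 °C) should give tert-butyl (dodec-11-en-1-yl){(1R,2S)-2-[(1R)-1-hydroxynon-8-en-1-yl]cyclopentyl}carbamate F6. Mesylation (MsCl, Et3N, CH2Cl2, 0 °C) gives (1R)-1-{(1S,2R)-2-[(tert-butoxycarbonyl)(dodec-11-en-1-yl)amino]cyclopentyl}non-8-en-1-yl methanesulfonate F7. HCl in 1,4-dioxane gives (1R)-1-[(1S,2R)-2-(dodec-11-en-1-ylamino)cyclopentyl]non-8-en-1-yl methanesulfonate hydrochloride F8. (PhCO2)2 and K2HPO4 in DMF give (1R)-1-{(1S,2R)-2-[(benzoyloxy)(dodec-11-en-1-yl)amino]cyclopentyl}non-8-en-1-yl methanesulfonate F9. K2CO3 in MeOH then frees the hydroxylamine oxygen, which should displace the mesylate with inversion (5-exo-tet) to give 13 with the (3S) configuration.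

**Further compounds**

F1 | step 3 | (1S,2R)-2-[(tert-butoxycarbonyl)amino]cyclopentane-1-carboxylic acid (purchased) | OC(=O)[C@H]1CCC[C@H]1NC(=O)OC(C)(C)C
F2 | step 3 | tert-butyl N-[(1R,2S)-2-[methoxy(methyl)carbamoyl]cyclopentyl]carbamate | CON(C)C(=O)[C@H]1CCC[C@H]1NC(=O)OC(C)(C)C
F3 | step 3 | tert-butyl N-[(1R,2S)-2-(non-8-enoyl)cyclopentyl]carbamate | C=CCCCCCCC(=O)[C@H]1CCC[C@H]1NC(=O)OC(C)(C)C
F4 | step 3 | 1-[(1S,2R)-2-aminocyclopentyl]non-8-en-1-one hydrochloride | C=CCCCCCCC(=O)[C@H]1CCC[C@H]1N.Cl
F5 | step 3 | dodec-11-enal | C=CCCCCCCCCCC=O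
F0 | step 6 | none | none
F6 | step 7 | tert-butyl (dodec-11-en-1-yl){(1R,2S)-2-[(1R)-1-hydroxynon-8-en-1-yl]cyclopentyl}carbamate | C=CCCCCCC[C@@H](O)[C@H]1CCC[C@H]1N(CCCCCCCCCCC=C)C(=O)OC(C)(C)C
F7 | step 7 | (1R)-1-{(1S,2R)-2-[(tert-butoxycarbonyl)(dodec-11-en-1-yl)amino]cyclopentyl}non-8-en-1-yl methanesulfonate | C=CCCCCCC[C@@H](OS(C)(=O)=O)[C@H]1CCC[C@H]1N(CCCCCCCCCCC=C)C(=O)OC(C)(C)C
F8 | step 7 | (1R)-1-[(1S,2R)-2-(dodec-11-en-1-ylamino)cyclopentyl]non-8-en-1-yl methanesulfonate hydrochloride | C=CCCCCCC[C@@H](OS(C)(=O)=O)[C@H]1CCC[C@H]1NCCCCCCCCCCC=C.Cl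
F9 | step 7 | (1R)-1-{(1S,2R)-2-[(benzoyloxy)(dodec-11-en-1-yl)amino]cyclopentyl}non-8-en-1-yl methanesulfonate | C=CCCCCCC[C@@H](OS(C)(=O)=O)[C@H]1CCC[C@H]1N(CCCCCCCCCCC=C)OC(=O)c1ccccc1
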